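**Plan**

- Locants: ring C1 (carries the side chain) to C6 (carbinol), oxirane at C3–C4 (methyl on C4), angelate on C5; side chain C7 (=CH2), C8 (angelate), C9, oxirane at C10–C11.
- Retrosynthesis: the C10–C11 and then the C3–C4 oxirane are removed, the ring is opened at C1–C6 to an acyclic aldehyde carrying a 2-substituted allylboronate, the CH2B unit is cut from C7 (alkenyl iodide, traced to a propargylic alcohol), and the chain is cut at C7–C8 (acetylide + amide) and C3=C4 (Wittig).
- Forward: the chain is joined at C3=C4, then C7–C8, then C7–CH2B; the only carbocycle arises in step 16; the ring oxirane and the side-chain oxirane follow in steps 17 and 18.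
- Stereochemistry: C5 from methyl (R)-isopropylidene glycerate; C8 by Noyori transfer hydrogenation; alkene geometries by a Z-selective Wittig reaction and a trans-hydrostannation; C1 and C6 in the ring closure; C3/C4 by hydroxyl-directed epoxidation; C10 by Shi epoxidation.
- Enabling feature: C6 (CH–OH) is bonded to C1, which carries the 1,1-disubstituted alkene C7=CH2. This homoallylic alcohol is the retron of a carbonyl allylation with allylic transposition, so one closure gives the ring, C1, C6, the exocyclic methylene and the only free hydroxyl.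

Key step: step 16

Remark: the zinc reagent IZnCH2Bpin is taken as a THF solution made beforehand from 2-(iodomethyl)-4,4,5,5-tetramethyl-1,3,2-dioxaborolane and zinc dust, and the catalyst enantiomer of step 8 is assigned by analogy with simple alkynyl ketones.

**Step 1**
Reactants: 1 methyl (R)-isopropylidene glycerate
Product: 2 glycerate Weinreb amide
Conditions: MeNHOMe·HCl, i-PrMgCl, THF, −20 °C
Reagents that add atoms: N,O-dimethylhydroxylamine hydrochloride, CNOC.Cl
Why: Aminolysis of the ester by the chloromagnesium amide formed in the flask (Weinreb amide synthesis), cold enough that the α-alkoxy stereocenter is not enolised.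

**Step 2**
Reactants: 2 glycerate Weinreb amide
Product: 4 (R)-dioxolanyl methyl ketone, via magnesium chelate 3 (not isolated)
Conditions: MeMgBr, THF, 0 °C; then pH 7 buffer
Reagents that add atoms: methylmagnesium bromide, C[Mg]Br
Why: Weinreb ketone synthesis, in which the chelated tetrahedral adduct blocks a second addition and releases the ketone only on work-up.

**Step 3**
Reactants: 5 (4-bromobut-1-yn-1-yl)trimethylsilane
Product: 6 silylbutynyl phosphonium bromide
Conditions: PPh3, MeCN, 80 °C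
Reagents that add atoms: triphenylphosphine, c1ccc(cc1)P(c1ccccc1)c1ccccc1
Why: SN2 quaternisation of the phosphine by a primary bromide (phosphonium salt formation).

**Step 4**
Reactants: 4 (R)-dioxolanyl methyl ketone; 6 silylbutynyl phosphonium bromide
Product: 8 (Z)-silyl enyne acetonide, via ylide 7 (not isolated)
Conditions: NaN(SiMe3)2, THF, −78 °C; then 4, −78 °C to rt
Reagents that add atoms: none
Why: Wittig olefination of an α-alkoxy methyl ketone with a non-stabilised ylide, a combination known to place the ylide substituent cis to the oxygenated carbon, which should give the (Z)-C3=C4 alkene the later ring needs while the cold, salt-free conditions leave C5 untouched.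

**Step 5**
Reactants: 8 (Z)-silyl enyne acetonide
Product: 9 (Z)-enyne acetonide with terminal alkyne
Conditions: K2CO3 (0.2 equiv), MeOH, rt
Reagents that add atoms: none
Why: Methoxide-induced protodesilylation of the alkynylsilane, which touches neither the acetal nor the alkene.

**Step 6**
Reactants: 10 4-methylpent-3-enoic acid
Product: 12 4-methylpent-3-enoic Weinreb amide, via acyl imidazole 11 (not isolated)
Conditions: 1,1'-carbonyldiimidazole, CH2Cl2, 0 °C; then MeNHOMe·HCl, rt
Reagents that add atoms: N,O-dimethylhydroxylamine hydrochloride, CNOC.Cl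
Why: Amide formation through the acyl imidazole under conditions mild enough to keep the β,γ-alkene out of conjugation.

**Step 7**
Reactants: 9 (Z)-enyne acetonide with terminal alkyne; 12 4-methylpent-3-enoic Weinreb amide
Product: 15 ynone, via lithium acetylide 13 (not isolated), via lithium hemiaminal alkoxide 14 (not isolated)
Conditions: n-BuLi, THF, −78 °C; then 12, −78 to 0 °C; then pH 7 buffer
Reagents that add atoms: none
Why: Acylation of a lithium acetylide by a Weinreb amide, which stops at the chelated adduct and gives the alkynyl ketone on neutral work-up.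

**Step 8**
Reactants: 15 ynone
Product: 16 (S)-propargylic alcohol
Conditions: Ru[(S,S)-TsNCH(Ph)CH(Ph)NH](η6-p-cymene) (1 mol %), i-PrOH, rt
Reagents that add atoms: none
Why: Noyori asymmetric transfer hydrogenation of an α,β-acetylenic ketone, in which the alkynyl group plays the part of the aryl group so that the (S,S)-catalyst should set C8 as (S), under base-free conditions that leave the skipped alkene in place.

**Step 9**
Reactants: 16 (S)-propargylic alcohol
Product: 17 (Z)-alkenylstannane
Conditions: [(C5Me5)RuCl]4 (2 mol %), Bu3SnH, CH2Cl2, rt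
Reagents that add atoms: tributyltin hydride, CCCC[SnH](CCCC)CCCC
Why: Ruthenium-catalysed trans-hydrostannation of a propargylic alcohol, in which the free hydroxyl steers tin to the proximal alkyne carbon (C7) and hydrogen adds anti, so that C2 and tin end cis on the new alkene.

**Step 10**
Reactants: 17 (Z)-alkenylstannane
Product: 18 (Z)-alkenyl iodide
Conditions: I2 (1.05 equiv), CH2Cl2, −78 °C
Reagents that add atoms: iodine, II
Why: Iododestannylation with retention of alkene geometry, far faster at −78 °C than iodoetherification of the other alkenes.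

**Step 11**
Reactants: 18 (Z)-alkenyl iodide
Product: 19 iodo triol
Conditions: AcOH/H2O (4:1), 40 °C
Reagents that add atoms: none
Why: Acid hydrolysis of the isopropylidene acetal, mild enough for the allylic alcohols and the alkenyl iodide.

**Step 12**
Reactants: 19 iodo triol
Product: 20 primary TBS ether
Conditions: TBSCl (1.05 equiv), imidazole, CH2Cl2, −20 to 0 °C
Reagents that add atoms: tert-butyldimethylsilyl chloride, CC(C)(C)[Si](C)(C)Cl
Why: Silylation selective for the primary hydroxyl over the two secondary allylic ones on steric grounds.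

**Step 13**
Reactants: 20 primary TBS ether
Product: 21 bis-angelate
Conditions: angelic acid, 2,4,6-trichlorobenzoyl chloride, Et3N, toluene, rt; then 20, 75 °C
Reagents that add atoms: angelic acid, C/C=C(/C)C(=O)O
Why: Yamaguchi-type esterification through the mixed anhydride without a nucleophilic catalyst, conditions known to transfer the angeloyl group without Z-to-E isomerisation, acylating the C5 and C8 hydroxyls in one operation.

**Step 14**
Reactants: 21 bis-angelate
Product: 22 silylated allylboronate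
Conditions: IZnCH2Bpin (2 equiv), Pd(PPh3)4 (5 mol %), THF, rt
Reagents that add atoms: (pinacolatoboryl)methylzinc iodide, CC1(C)OB(C[Zn]I)OC1(C)C
Why: Negishi coupling of an alkenyl iodide with the α-boryl alkylzinc reagent, a known route to allylboronates that retains alkene geometry, with oxidative addition of zerovalent palladium into the C–I bond expected to outpace ionisation of the hindered allylic esters.

**Step 15**
Reactants: 22 silylated allylboronate
Product: 23 hydroxy allylboronate
Conditions: camphorsulfonic acid (10 mol %), MeOH/CH2Cl2, 0 °C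
Reagents that add atoms: none
Why: Acid-catalysed methanolysis of the primary silyl ether, in a medium that suppresses 1,2-acyl migration and leaves the pinacol allylboronate intact.

**Step 16**
Reactants: 23 hydroxy allylboronate
Product: 26 all-cis cyclohexenol, via aldehyde 24 (not isolated), via pinacol borate 25 (not isolated)
Conditions: Dess–Martin periodinane, pyridine, CH2Cl2/MeCN, 0 °C to rt; then pH 7 buffer
Reagents that add atoms: none
Why: Dess–Martin oxidation of the only free hydroxyl gives aldehyde 24, whose carbonyl oxygen binds boron so that the allyl unit is transferred through a closed six-membered chair: C1 attacks C6 while the B–CH2 bond breaks and C7=CH2 forms, giving borate 25, which is hydrolysed on work-up. The closest known reaction type is the intramolecular allylboration of ω-oxo allylboronates set off by oxidation or acetal cleavage. The cyclohexene closes by a 6-exo-trig attack on the formyl carbon, with the carbonyl and allyl π bonds both ending outside the new ring, which is cis-fused to the boron-containing chair. The C1/C6 relationship is set by the alkene geometry kept since step 9: C2 is cis to CH2B and therefore axial on the chair while C5 is equatorial, which places the C6 hydroxyl and the C1 side chain cis. The aldehyde face is set by C5: in the polar Felkin–Anh arrangement the C5–O bond lies antiperiplanar to the forming C1–C6 bond, the angelate is pseudoequatorial and the new hydroxyl comes out cis to it. The step needs this facial selectivity against the conformer with a pseudoaxial angelate, and a chemoselective oxidation; the acceptor ability of the acyloxy C–O bond and the polar co-solvent, which damps the dipole-minimised alternative, serve the first, and the absence of any other hydroxyl secures the second.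

**Step 17**
Reactants: 26 all-cis cyclohexenol
Product: 27 ring epoxide
Conditions: VO(acac)2 (5 mol %), t-BuOOH (in decane), CH2Cl2, 0 °C to rt
Reagents that add atoms: tert-butyl hydroperoxide, CC(C)(C)OO
Why: Vanadium-catalysed hydroxyl-directed epoxidation of a cyclic homoallylic alcohol, in which the peroxide bound at C6–OH delivers oxygen to the ring alkene on the hydroxyl face (C3 and C4 set cis to OH), the trisubstituted ring alkene being preferred over C7=CH2 and the remote alkene not being reached.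

**Step 18**
Reactants: 27 ring epoxide
Product: 28 target CNP0296086.3
Conditions: D-fructose-derived Shi ketone (1 equiv), Oxone (2KHSO5·KHSO4·K2SO4), NaHCO3 (pH about 8), MeCN/dimethoxymethane/aq. Na2EDTA, 0 °C
Reagents that add atoms: Oxone (active component potassium peroxymonosulfate), [K+].[O-]S(=O)(=O)OO
Why: Shi asymmetric epoxidation, in which the chiral dioxirane attacks the electron-rich trisubstituted C10=C11 bond through the spiro transition state to set C10 as (R), while C7=CH2 and the enoates are poor substrates and the near-neutral pH protects the cis-hydroxy ester from acyl migration.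

**Compound list**

1 | methyl (4R)-2,2-dimethyl-1,3-dioxolane-4-carboxylate | COC(=O)[C@H]1COC(C)(C)O1 | starting material
2 | (4R)-N-methoxy-N,2,2-trimethyl-1,3-dioxolane-4-carboxamide | CON(C)C(=O)[C@H]1COC(C)(C)O1 | intermediate
3 | bromomagnesium 1-[(4R)-2,2-dimethyl-1,3-dioxolan-4-yl]-1-[methoxy(methyl)amino]ethan-1-olate (magnesium chelate) | CC(O[Mg]Br)(N(C)OC)[C@H]1COC(C)(C)O1 | intermediate (not isolated)
4 | 1-[(4R)-2,2-dimethyl-1,3-dioxolan-4-yl]ethan-1-one | CC(=O)[C@H]1COC(C)(C)O1 | intermediate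
5 | (4-bromobut-1-yn-1-yl)trimethylsilane | C[Si](C)(C)C#CCCBr | starting material
6 | triphenyl[4-(trimethylsilyl)but-3-yn-1-yl]phosphonium bromide | C[Si](C)(C)C#CCC[P+](c1ccccc1)(c1ccccc1)c1ccccc1.[Br-] | intermediate
7 | triphenyl[4-(trimethylsilyl)but-3-yn-1-ylidene]phosphorane (ylide) | C[Si](C)(C)C#CCC=P(c1ccccc1)(c1ccccc1)c1ccccc1 | intermediate (not isolated)
8 | (4S)-2,2-dimethyl-4-[(2Z)-6-(trimethylsilyl)hex-2-en-5-yn-2-yl]-1,3-dioxolane | C[Si](C)(C)C#CC/C=C(C)\[C@H]1COC(C)(C)O1 | intermediate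
9 | (4S)-4-[(2Z)-hex-2-en-5-yn-2-yl]-2,2-dimethyl-1,3-dioxolane | C#CC/C=C(C)\[C@H]1COC(C)(C)O1 | intermediate
10 | 4-methylpent-3-enoic acid | CC(C)=CCC(=O)O | starting material
11 | 1-(1H-imidazol-1-yl)-4-methylpent-3-en-1-one (acyl imidazole) | CC(C)=CCC(=O)n1ccnc1 | intermediate (not isolated)
12 | N-methoxy-N,4-dimethylpent-3-enamide | CON(C)C(=O)CC=C(C)C | intermediate
13 | lithium acetylide of 9 | [Li]C#CC/C=C(C)\[C@H]1COC(C)(C)O1 | intermediate (not isolated)
14 | lithium alkoxide of the tetrahedral adduct of 13 and 12 | CC(C)=CCC(O[Li])(N(C)OC)C#CC/C=C(C)\[C@H]1COC(C)(C)O1 | intermediate (not isolated)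
15 | (9Z)-10-[(4S)-2,2-dimethyl-1,3-dioxolan-4-yl]-2-methylundeca-2,9-dien-6-yn-5-one | CC(C)=CCC(=O)C#CC/C=C(C)\[C@H]1COC(C)(C)O1 | intermediate
16 | (5S,9Z)-10-[(4S)-2,2-dimethyl-1,3-dioxolan-4-yl]-2-methylundeca-2,9-dien-6-yn-5-ol | CC(C)=CC[C@H](O)C#CC/C=C(C)\[C@H]1COC(C)(C)O1 | intermediate
17 | (5S,6Z,9Z)-10-[(4S)-2,2-dimethyl-1,3-dioxolan-4-yl]-2-methyl-6-(tributylstannyl)undeca-2,6,9-trien-5-ol | CC(C)=CC[C@H](O)/C([Sn](CCCC)(CCCC)CCCC)=C/C/C=C(C)\[C@H]1COC(C)(C)O1 | intermediate
18 | (5S,6Z,9Z)-10-[(4S)-2,2-dimethyl-1,3-dioxolan-4-yl]-6-iodo-2-methylundeca-2,6,9-trien-5-ol | CC(C)=CC[C@H](O)/C(I)=C/C/C=C(C)\[C@H]1COC(C)(C)O1 | intermediate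
19 | (2S,3Z,6Z,8S)-7-iodo-3,11-dimethyldodeca-3,6,10-triene-1,2,8-triol | CC(C)=CC[C@H](O)/C(I)=C/C/C=C(C)\[C@H](O)CO | intermediate
20 | (2S,3Z,6Z,8S)-1-{[tert-butyl(dimethyl)silyl]oxy}-7-iodo-3,11-dimethyldodeca-3,6,10-triene-2,8-diol | CC(C)=CC[C@H](O)/C(I)=C/C/C=C(C)\[C@H](O)CO[Si](C)(C)C(C)(C)C | intermediate
21 | (2S,3Z,6Z,8S)-1-{[tert-butyl(dimethyl)silyl]oxy}-7-iodo-3,11-dimethyldodeca-3,6,10-triene-2,8-diyl bis[(2Z)-2-methylbut-2-enoate] | CC(C)=CC[C@H](OC(=O)/C(C)=C\C)/C(I)=C/C/C=C(C)\[C@H](OC(=O)/C(C)=C\C)CO[Si](C)(C)C(C)(C)C | intermediate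
22 | (2S,3Z,6E,8S)-1-{[tert-butyl(dimethyl)silyl]oxy}-3,11-dimethyl-7-[(4,4,5,5-tetramethyl-1,3,2-dioxaborolan-2-yl)methyl]dodeca-3,6,10-triene-2,8-diyl bis[(2Z)-2-methylbut-2-enoate] (CH2B cis to the C5 methylene of the chain) | CC(C)=CC[C@H](OC(=O)/C(C)=C\C)/C(CB1OC(C)(C)C(C)(C)O1)=C/C/C=C(C)\[C@H](OC(=O)/C(C)=C\C)CO[Si](C)(C)C(C)(C)C | intermediate
23 | (2S,3Z,6E,8S)-1-hydroxy-3,11-dimethyl-7-[(4,4,5,5-tetramethyl-1,3,2-dioxaborolan-2-yl)methyl]dodeca-3,6,10-triene-2,8-diyl bis[(2Z)-2-methylbut-2-enoate] | CC(C)=CC[C@H](OC(=O)/C(C)=C\C)/C(CB1OC(C)(C)C(C)(C)O1)=C/C/C=C(C)\[C@H](OC(=O)/C(C)=C\C)CO | intermediate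
24 | (2S,3Z,6E,8S)-3,11-dimethyl-1-oxo-7-[(4,4,5,5-tetramethyl-1,3,2-dioxaborolan-2-yl)methyl]dodeca-3,6,10-triene-2,8-diyl bis[(2Z)-2-methylbut-2-enoate] | CC(C)=CC[C@H](OC(=O)/C(C)=C\C)/C(CB1OC(C)(C)C(C)(C)O1)=C/C/C=C(C)\[C@H](OC(=O)/C(C)=C\C)C=O | intermediate (not isolated)
25 | pinacol borate of 26 (boron on the C6 oxygen) | C=C([C@H](CC=C(C)C)OC(=O)/C(C)=C\C)[C@@H]1CC=C(C)[C@H](OC(=O)/C(C)=C\C)[C@@H]1OB2OC(C)(C)C(C)(C)O2 | intermediate (not isolated)
26 | (1S,5S,6R)-6-hydroxy-2-methyl-5-[(3S)-6-methyl-3-{[(2Z)-2-methylbut-2-enoyl]oxy}hepta-1,5-dien-2-yl]cyclohex-2-en-1-yl (2Z)-2-methylbut-2-enoate (ester, hydroxyl and side chain all cis) | C=C([C@H](CC=C(C)C)OC(=O)/C(C)=C\C)[C@@H]1CC=C(C)[C@H](OC(=O)/C(C)=C\C)[C@@H]1O | intermediate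
27 | (1S,2R,3R,4S,6S)-3-hydroxy-1-methyl-4-[(3S)-6-methyl-3-{[(2Z)-2-methylbut-2-enoyl]oxy}hepta-1,5-dien-2-yl]-7-oxabicyclo[4.1.0]heptan-2-yl (2Z)-2-methylbut-2-enoate | C=C([C@H](CC=C(C)C)OC(=O)/C(C)=C\C)[C@@H]1C[C@@H]2O[C@]2(C)[C@H](OC(=O)/C(C)=C\C)[C@@H]1O | intermediate
28 | (1S,2R,3R,4S,6S)-4-[(3S)-4-[(2R)-3,3-dimethyloxiran-2-yl]-3-{[(2Z)-2-methylbut-2-enoyl]oxy}but-1-en-2-yl]-3-hydroxy-1-methyl-7-oxabicyclo[4.1.0]heptan-2-yl (2Z)-2-methylbut-2-enoate (CNP0296086.3) | C=C([C@H](C[C@H]1OC1(C)C)OC(=O)/C(C)=C\C)[C@@H]1C[C@@H]2O[C@]2(C)[C@H](OC(=O)/C(C)=C\C)[C@@H]1O | target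

Total step count: 18. Longest linear sequence: 16 steps (1, 2, 4, 5, 7 to 18); steps 3 and 6 prepare the two side fragments.

**Steps most likely to fail**

Step 16. The weak point is facial selectivity with respect to C5. A transition state with a pseudoaxial angelate has no A(1,2) strain with the C4 methyl and has the C–O and C=O dipoles opposed. It would give the diastereomer with the C5 ester trans to the new hydroxyl, which cannot be repaired later. The fallback sets out from 16 and comes back at 26. Palladium-catalysed syn-hydrostannation of 16 (Bu3SnH, PdCl2(PPh3)2, THF) would put tin on the same carbon but hydrogen syn, giving the (E)-alkenylstannane F1 and, after iodolysis, the (E)-alkenyl iodide F2. The operations of steps 11 to 15 would lead through the iodo triol F3, the primary silyl ether F4, the bis-angelate F5 and the silylated allylboronate F6 to the hydroxy allylboronate F7, whose boron-bearing methylene is trans to C2. Oxidation as in step 16 would give the aldehyde F8, which should close through a trans-fused chair to the pinacol borate F9 and, after hydrolysis, the 6-epi cyclohexenol F10. In that chair the arrangement with the C5–O bond anti to the forming bond is also the all-equatorial one, and the competing conformer gains nothing from dipole opposition. F10 would have the C5 ester and the C1 side chain cis and the C6 hydroxyl trans to both. Dess–Martin oxidation to the cyclohexenone F11 and reduction with K[s-Bu3BH] at −78 °C from the equatorial direction would then give the axial, all-cis alcohol 26.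

Step 14. Slow transmetalation could let zerovalent palladium ionise the allylic angelates, with loss of an ester by substitution or elimination, and the allylboronate could be lost by protodeboronation on purification. The fallback sets out from 18 and comes back at 22. The same Negishi coupling run on 18, which carries no allylic ester, would give the allylboronate acetonide F12. Acetal hydrolysis (AcOH/H2O) would give the boryl triol F13, silylation (TBSCl, imidazole) the boryl silyl ether F14, and double angeloylation as in step 13 would give 22.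

Step 13. The hindered C8 hydroxyl next to the iodoalkene may acylate incompletely, and forcing conditions may isomerise the angeloyl group to the (E)-ester. The fallback sets out from 20 and comes back at 21. Esterification of both hydroxyls with 2-[bis(2,2,2-trifluoroethoxy)phosphoryl]propanoic acid (DCC, DMAP, CH2Cl2) would give the bis(phosphonopropionate) F15. A double Still–Gennari olefination with acetaldehyde (KN(SiMe3)2, 18-crown-6, THF, −78 °C) would then build both (Z)-2-methylbut-2-enoates on the substrate and give 21.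

**Further compounds**

F1 | step 16 | (5S,6E,9Z)-10-[(4S)-2,2-dimethyl-1,3-dioxolan-4-yl]-2-methyl-6-(tributylstannyl)undeca-2,6,9-trien-5-ol | CC(C)=CC[C@H](O)/C([Sn](CCCC)(CCCC)CCCC)=C\C/C=C(C)\[C@H]1COC(C)(C)O1
F2 | step 16 | (5S,6E,9Z)-10-[(4S)-2,2-dimethyl-1,3-dioxolan-4-yl]-6-iodo-2-methylundeca-2,6,9-trien-5-ol | CC(C)=CC[C@H](O)/C(I)=C\C/C=C(C)\[C@H]1COC(C)(C)O1
F3 | step 16 | (2S,3Z,6E,8S)-7-iodo-3,11-dimethyldodeca-3,6,10-triene-1,2,8-triol | CC(C)=CC[C@H](O)/C(I)=C\C/C=C(C)\[C@H](O)CO
F4 | step 16 | (2S,3Z,6E,8S)-1-{[tert-butyl(dimethyl)silyl]oxy}-7-iodo-3,11-dimethyldodeca-3,6,10-triene-2,8-diol | CC(C)=CC[C@H](O)/C(I)=C\C/C=C(C)\[C@H](O)CO[Si](C)(C)C(C)(C)C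
F5 | step 16 | (2S,3Z,6E,8S)-1-{[tert-butyl(dimethyl)silyl]oxy}-7-iodo-3,11-dimethyldodeca-3,6,10-triene-2,8-diyl bis[(2Z)-2-methylbut-2-enoate] | CC(C)=CC[C@H](OC(=O)/C(C)=C\C)/C(I)=C\C/C=C(C)\[C@H](OC(=O)/C(C)=C\C)CO[Si](C)(C)C(C)(C)C
F6 | step 16 | (2S,3Z,6Z,8S)-1-{[tert-butyl(dimethyl)silyl]oxy}-3,11-dimethyl-7-[(4,4,5,5-tetramethyl-1,3,2-dioxaborolan-2-yl)methyl]dodeca-3,6,10-triene-2,8-diyl bis[(2Z)-2-methylbut-2-enoate] | CC(C)=CC[C@H](OC(=O)/C(C)=C\C)/C(CB1OC(C)(C)C(C)(C)O1)=C\C/C=C(C)\[C@H](OC(=O)/C(C)=C\C)CO[Si](C)(C)C(C)(C)C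
F7 | step 16 | (2S,3Z,6Z,8S)-1-hydroxy-3,11-dimethyl-7-[(4,4,5,5-tetramethyl-1,3,2-dioxaborolan-2-yl)methyl]dodeca-3,6,10-triene-2,8-diyl bis[(2Z)-2-methylbut-2-enoate] | CC(C)=CC[C@H](OC(=O)/C(C)=C\C)/C(CB1OC(C)(C)C(C)(C)O1)=C\C/C=C(C)\[C@H](OC(=O)/C(C)=C\C)CO
F8 | step 16 | (2S,3Z,6Z,8S)-3,11-dimethyl-1-oxo-7-[(4,4,5,5-tetramethyl-1,3,2-dioxaborolan-2-yl)methyl]dodeca-3,6,10-triene-2,8-diyl bis[(2Z)-2-methylbut-2-enoate] | CC(C)=CC[C@H](OC(=O)/C(C)=C\C)/C(CB1OC(C)(C)C(C)(C)O1)=C\C/C=C(C)\[C@H](OC(=O)/C(C)=C\C)C=O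
F9 | step 16 | pinacol borate of F10 (boron on the C6 oxygen) | C=C([C@H](CC=C(C)C)OC(=O)/C(C)=C\C)[C@@H]1CC=C(C)[C@H](OC(=O)/C(C)=C\C)[C@H]1OB2OC(C)(C)C(C)(C)O2
F10 | step 16 | (1S,5S,6S)-6-hydroxy-2-methyl-5-[(3S)-6-methyl-3-{[(2Z)-2-methylbut-2-enoyl]oxy}hepta-1,5-dien-2-yl]cyclohex-2-en-1-yl (2Z)-2-methylbut-2-enoate | C=C([C@H](CC=C(C)C)OC(=O)/C(C)=C\C)[C@@H]1CC=C(C)[C@H](OC(=O)/C(C)=C\C)[C@H]1O
F11 | step 16 | (1S,5S)-2-methyl-5-[(3S)-6-methyl-3-{[(2Z)-2-methylbut-2-enoyl]oxy}hepta-1,5-dien-2-yl]-6-oxocyclohex-2-en-1-yl (2Z)-2-methylbut-2-enoate | C=C([C@H](CC=C(C)C)OC(=O)/C(C)=C\C)[C@@H]1CC=C(C)[C@H](OC(=O)/C(C)=C\C)C1=O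
F12 | step 14 | (5S,6E,9Z)-10-[(4S)-2,2-dimethyl-1,3-dioxolan-4-yl]-2-methyl-6-[(4,4,5,5-tetramethyl-1,3,2-dioxaborolan-2-yl)methyl]undeca-2,6,9-trien-5-ol | CC(C)=CC[C@H](O)/C(CB1OC(C)(C)C(C)(C)O1)=C/C/C=C(C)\[C@H]2COC(C)(C)O2
F13 | step 14 | (2S,3Z,6E,8S)-3,11-dimethyl-7-[(4,4,5,5-tetramethyl-1,3,2-dioxaborolan-2-yl)methyl]dodeca-3,6,10-triene-1,2,8-triol | CC(C)=CC[C@H](O)/C(CB1OC(C)(C)C(C)(C)O1)=C/C/C=C(C)\[C@H](O)CO
F14 | step 14 | (2S,3Z,6E,8S)-1-{[tert-butyl(dimethyl)silyl]oxy}-3,11-dimethyl-7-[(4,4,5,5-tetramethyl-1,3,2-dioxaborolan-2-yl)methyl]dodeca-3,6,10-triene-2,8-diol | CC(C)=CC[C@H](O)/C(CB1OC(C)(C)C(C)(C)O1)=C/C/C=C(C)\[C@H](O)CO[Si](C)(C)C(C)(C)C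
F15 | step 13 | (2S,3Z,6Z,8S)-1-{[tert-butyl(dimethyl)silyl]oxy}-7-iodo-3,11-dimethyldodeca-3,6,10-triene-2,8-diyl bis{2-[bis(2,2,2-trifluoroethoxy)phosphoryl]propanoate} | CC(C)=CC[C@H](OC(=O)C(C)P(=O)(OCC(F)(F)F)OCC(F)(F)F)/C(I)=C/C/C=C(C)\[C@H](OC(=O)C(C)P(=O)(OCC(F)(F)F)OCC(F)(F)F)CO[Si](C)(C)C(C)(C)C
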